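**Plan**

- Retrosynthesis (prostanoid numbering: C1 ester carbon, C8–C12 the ring): the C12 acetate is removed, then C11–C12 is cut and a hydrogen is returned to C7. This is possible because the C12 carbinol oxygen, ring carbons C8–C12, the C9 carbonyl and the C7=C8 and C10=C11 alkenes are together an isomer of a 2,3-dialkyl-4-pyranone with its ring oxygen on C12 (pyranone 16).
- The pyranone is cut at O–C11 (acetal cyclodehydration), C7–C8 (C-propargylation of a β-diketone), C8–C12 (Claisen-type acylation) and C4–C5 (ynone formation).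
- Forward: the acyl piece 6 (steps 1–3) and the propargylic bromide 13 (steps 4–7) are joined at C7–C8 (step 8). The pyranone ring closes (step 9), the alkyne is reduced to the 5Z alkene (step 10), light contracts the pyranone to the cyclopentenone (step 11), and the C12 alcohol is acetylated (step 12).
- Stereochemistry: C4 (R) comes from catalyst-controlled transfer hydrogenation of ynone 9; 14Z,17Z come from the starting dienol; 5Z from Lindlar reduction; 7E from the geometry of proton loss. C12 is created in step 11 without facial bias, and the 12S isomer is separated from its epimer, which is a diastereomer because C4 is already fixed.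

Key step: step 11

Assumption: the photochemical contraction is taken to show no facial preference, so the route counts on chromatographic separation of the two C12 epimers (diastereomers through the resolved C4 centre) and not on induction.

**Route**

Step 1
Reactants: 1 (3Z,6Z)-nona-3,6-dien-1-ol
Product: 2 (3Z,6Z)-nona-3,6-dienoic acid
Conditions: CrO3, H2SO4, H2O (Jones reagent), acetone, 0 °C
Reagents that add atoms: water, O
Why: Jones oxidation takes the primary homoallylic alcohol through the aldehyde hydrate to the acid quickly at 0 °C, conditions under which (Z)-3-alkenols are known to give (Z)-3-alkenoic acids without double-bond migration.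

Step 2
Reactants: 2 (3Z,6Z)-nona-3,6-dienoic acid
Product: 3 (3Z,6Z)-nona-3,6-dienoyl chloride
Conditions: (COCl)2, DMF (cat.), CH2Cl2, 0 °C to rt; evaporate, use crude
Reagents that add atoms: oxalyl chloride, ClC(=O)C(=O)Cl
Why: Acid chloride formation through the chloroiminium species from DMF and oxalyl chloride is base-free and gives only gaseous by-products, so the skipped Z,Z-diene and the β,γ-unsaturation should be preserved.

Step 3
Reactants: 3 (3Z,6Z)-nona-3,6-dienoyl chloride; 4 4,4-dimethoxybutan-2-one
Product: 6 (7Z,10Z)-1,1-dimethoxytrideca-7,10-diene-3,5-dione, via lithium 4,4-dimethoxybut-1-en-2-olate 5 (not isolated)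
Conditions: LiN(SiMe3)2 (2.2 equiv), 4 (2.1 equiv), THF, −78 °C; then 3 (1.0 equiv), −78 °C; aq NH4Cl; rapid filtration through Et3N-deactivated silica
Reagents that add atoms: none
Why: Crossed Claisen-type C-acylation in which the kinetic lithium enolate at the methyl group of 4 is acylated by 3 at −78 °C, while the second equivalent of enolate deprotonates the more acidic β-diketone as it forms and so protects it from over-acylation and from migration of the β,γ-alkene.

Step 4
Reactants: 7 tert-butyldimethyl(prop-2-yn-1-yloxy)silane; 8 methyl 4-chloro-4-oxobutanoate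
Product: 9 methyl 7-[(tert-butyldimethylsilyl)oxy]-4-oxohept-5-ynoate
Conditions: PdCl2(PPh3)2 (2 mol %), CuI (4 mol %), Et3N (1.2 equiv), THF, rt
Reagents that add atoms: none
Why: Acyl Sonogashira coupling, in which oxidative addition of the acid chloride to zerovalent palladium formed in situ and transmetalation of the copper acetylide give the ynone under conditions that leave the methyl ester and the silyl ether untouched.

Step 5
Reactants: 9 methyl 7-[(tert-butyldimethylsilyl)oxy]-4-oxohept-5-ynoate
Product: 11 methyl (4R)-4-acetoxy-7-[(tert-butyldimethylsilyl)oxy]hept-5-ynoate, via (4R)-hydroxy ester 10 (not isolated)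
Conditions: Ru[(R,R)-TsDPEN](p-cymene) (1 mol %, preformed amido complex), i-PrOH, 25 °C; evaporate; then Ac2O, pyridine, DMAP (cat.), CH2Cl2, 0 °C
Reagents that add atoms: acetic anhydride, CC(=O)OC(C)=O
Why: Asymmetric transfer hydrogenation of an alkynyl ketone by the bifunctional ruthenium hydride, in which the (R,R)-ligand should deliver hydride to the carbonyl face that gives the (R)-propargylic alcohol (the alkynyl group takes the place that aryl takes in aryl ketones), so C4 is set under catalyst control, and acetylation of the crude alcohol forestalls γ-lactonisation.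

Step 6
Reactants: 11 methyl (4R)-4-acetoxy-7-[(tert-butyldimethylsilyl)oxy]hept-5-ynoate
Product: 12 methyl (4R)-4-acetoxy-7-hydroxyhept-5-ynoate
Conditions: HF·pyridine, THF/pyridine, 0 °C to rt
Reagents that add atoms: none
Why: Fluoride-mediated cleavage of the primary silyl ether under buffered conditions that touch neither the acetate nor the methyl ester, and acyl migration across the linear alkyne is not possible.

Step 7
Reactants: 12 methyl (4R)-4-acetoxy-7-hydroxyhept-5-ynoate
Product: 13 methyl (4R)-4-acetoxy-7-bromohept-5-ynoate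
Conditions: CBr4, PPh3, CH2Cl2, 0 °C
Reagents that add atoms: carbon tetrabromide, BrC(Br)(Br)Br
Why: Appel reaction, in which bromide displaces the alkoxyphosphonium group at the primary propargylic carbon under neutral conditions, remote from the C4 stereocentre.

Step 8
Reactants: 6 (7Z,10Z)-1,1-dimethoxytrideca-7,10-diene-3,5-dione; 13 methyl (4R)-4-acetoxy-7-bromohept-5-ynoate
Product: 14 methyl (4R,11Z,14Z)-4-acetoxy-8-(3,3-dimethoxypropanoyl)-9-oxoheptadeca-11,14-dien-5-ynoate (C8 epimers and enol forms)
Conditions: K2CO3 (1.5 equiv), acetone, rt, slow addition of 13 (1.0 equiv)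
Reagents that add atoms: none
Why: C-alkylation of the potassium enolate of a β-diketone by a reactive primary propargylic bromide (SN2), in which the weak base deprotonates only the carbon between the two carbonyls, the acetal, acetate and ester resist the conditions, and the new C8 centre needs no control because it becomes sp2 in step 9.

Step 9
Reactants: 14 methyl (4R,11Z,14Z)-4-acetoxy-8-(3,3-dimethoxypropanoyl)-9-oxoheptadeca-11,14-dien-5-ynoate
Product: 15 methyl (4R)-4-acetoxy-7-{2-[(2Z,5Z)-octa-2,5-dien-1-yl]-4-oxo-4H-pyran-3-yl}hept-5-ynoate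
Conditions: CF3CO2H, CH2Cl2, 0 °C to rt
Reagents that add atoms: none
Why: Acid-catalysed cyclodehydration of a 5,5-dimethoxy-1,3-diketone, in which the enol oxygen of the C12 carbonyl adds to the oxocarbenium ion from the acetal (O–C11 bond, the only six-membered closure available) and two molecules of methanol are lost to give the aromatic 4-pyranone.

Step 10
Reactants: 15 methyl (4R)-4-acetoxy-7-{2-[(2Z,5Z)-octa-2,5-dien-1-yl]-4-oxo-4H-pyran-3-yl}hept-5-ynoate
Product: 16 methyl (4R,5Z)-4-acetoxy-7-{2-[(2Z,5Z)-octa-2,5-dien-1-yl]-4-oxo-4H-pyran-3-yl}hept-5-enoate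
Conditions: H2 (1 atm), Lindlar catalyst (Pd on CaCO3 poisoned with Pb(OAc)2), quinoline, EtOAc, rt, stopped at one equivalent of H2
Reagents that add atoms: none
Why: Lindlar semihydrogenation, in which syn addition of hydrogen on the lead-poisoned palladium surface converts the alkyne into the 5Z alkene while the isolated Z-alkenes, the pyranone and the allylic acetate react much more slowly.

Step 11
Reactants: 16 methyl (4R,5Z)-4-acetoxy-7-{2-[(2Z,5Z)-octa-2,5-dien-1-yl]-4-oxo-4H-pyran-3-yl}hept-5-enoate
Product: 19 methyl (4R,5Z,7E)-4-acetoxy-7-[(2S)-2-hydroxy-2-[(2Z,5Z)-octa-2,5-dien-1-yl]-5-oxocyclopent-3-en-1-ylidene]hept-5-enoate, via epoxy oxyallyl zwitterion 17 (not isolated), via epoxy dienol 18 (not isolated)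
Conditions: hν (254 nm, low-pressure Hg lamp), degassed (CF3)2CHOH, i-Pr2NEt (2 equiv), 3 mM, 5 °C, FEP-tubing flow reactor, low conversion per pass (about one third) with recycling of 16; silica chromatography, then preparative HPLC
Reagents that add atoms: none
Why: Proposed new method: excitation of the 4-pyranone should induce disrotatory 4π closure between the two oxygen-bearing carbons C11 and C12, which closes the five-membered carbocycle and gives the 6-oxabicyclo[3.1.0]hexenyl oxyallyl zwitterion 17; the closest known reaction type is the photochemical ring contraction of 4-pyranones in which this zwitterion is captured by hydroxylic solvents or tethered nucleophiles to give 4-hydroxycyclopent-2-enones. Here the strongly ionising but non-nucleophilic solvent offers no nucleophile, so the C8 terminus, whose only adjacent hydrogens are the C7 pair that is also allylic to C5=C6, should lose a proton to the hexafluoroisopropoxide buffer in an E1-like step (the way oxyallyl cations of Nazarov cyclisations end) to give epoxy dienol 18. Vinylogous opening of the epoxide at C11 by the C9–C10 enol then leaves the oxygen on C12 and creates the C10=C11 alkene, which is the known isomerisation of a β,γ-epoxy ketone to a γ-hydroxy enone. The 7E geometry is expected because C6 turns away from the solvated in-plane C9 oxygen during proton loss (allylic 1,3-strain), and the position of the new alkene is secured because C10 carries no alkyl group. The new C12 stereocentre is fixed by the face on which the two termini rotate together; nothing in 16 biases it, so both epimers are expected, and the resolved C4 centre serves only to make them separable diastereomers, the 12S isomer being isolated by HPLC. Low conversion per pass in flow and exclusion of oxygen are meant to limit E/Z photoisomerisation of the dienone product and the competing oxygen walk to the 2-pyranone.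

Step 12
Reactants: 19 methyl (4R,5Z,7E)-4-acetoxy-7-[(2S)-2-hydroxy-2-[(2Z,5Z)-octa-2,5-dien-1-yl]-5-oxocyclopent-3-en-1-ylidene]hept-5-enoate
Product: 20 methyl (4R,5Z,7E)-4-acetoxy-7-[(2S)-2-acetoxy-2-[(2Z,5Z)-octa-2,5-dien-1-yl]-5-oxocyclopent-3-en-1-ylidene]hept-5-enoate
Conditions: Ac2O, DMAP, Et3N, CH2Cl2, rt
Reagents that add atoms: acetic anhydride, CC(=O)OC(C)=O
Why: DMAP-catalysed acylation through the N-acetylpyridinium ion is the standard way to acetylate a hindered tertiary alcohol, is mild enough for the cross-conjugated dienone, and does not touch the C–O bond at C12, so its configuration is kept.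

**Compound list**

1 | (3Z,6Z)-nona-3,6-dien-1-ol | CC/C=C\C/C=C\CCO | starting material
2 | (3Z,6Z)-nona-3,6-dienoic acid | CC/C=C\C/C=C\CC(=O)O | intermediate
3 | (3Z,6Z)-nona-3,6-dienoyl chloride | CC/C=C\C/C=C\CC(=O)Cl | intermediate
4 | 4,4-dimethoxybutan-2-one | CC(=O)CC(OC)OC | starting material
5 | lithium 4,4-dimethoxybut-1-en-2-olate | [Li+].[O-]C(=C)CC(OC)OC | intermediate
6 | (7Z,10Z)-1,1-dimethoxytrideca-7,10-diene-3,5-dione | CC/C=C\C/C=C\CC(=O)CC(=O)CC(OC)OC | intermediate
7 | tert-butyldimethyl(prop-2-yn-1-yloxy)silane | C#CCO[Si](C)(C)C(C)(C)C | starting material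
8 | methyl 4-chloro-4-oxobutanoate | COC(=O)CCC(=O)Cl | starting material
9 | methyl 7-[(tert-butyldimethylsilyl)oxy]-4-oxohept-5-ynoate | COC(=O)CCC(=O)C#CCO[Si](C)(C)C(C)(C)C | intermediate
10 | methyl (4R)-7-[(tert-butyldimethylsilyl)oxy]-4-hydroxyhept-5-ynoate | COC(=O)CC[C@@H](O)C#CCO[Si](C)(C)C(C)(C)C | intermediate
11 | methyl (4R)-4-acetoxy-7-[(tert-butyldimethylsilyl)oxy]hept-5-ynoate | COC(=O)CC[C@@H](OC(C)=O)C#CCO[Si](C)(C)C(C)(C)C | intermediate
12 | methyl (4R)-4-acetoxy-7-hydroxyhept-5-ynoate | COC(=O)CC[C@@H](OC(C)=O)C#CCO | intermediate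
13 | methyl (4R)-4-acetoxy-7-bromohept-5-ynoate | COC(=O)CC[C@@H](OC(C)=O)C#CCBr | intermediate
14 | methyl (4R,11Z,14Z)-4-acetoxy-8-(3,3-dimethoxypropanoyl)-9-oxoheptadeca-11,14-dien-5-ynoate (C8 epimers and enol forms) | CC/C=C\C/C=C\CC(=O)C(CC#C[C@@H](CCC(=O)OC)OC(C)=O)C(=O)CC(OC)OC | intermediate
15 | methyl (4R)-4-acetoxy-7-{2-[(2Z,5Z)-octa-2,5-dien-1-yl]-4-oxo-4H-pyran-3-yl}hept-5-ynoate | CC/C=C\C/C=C\CC1=C(CC#C[C@@H](CCC(=O)OC)OC(C)=O)C(=O)C=CO1 | intermediate
16 | methyl (4R,5Z)-4-acetoxy-7-{2-[(2Z,5Z)-octa-2,5-dien-1-yl]-4-oxo-4H-pyran-3-yl}hept-5-enoate | CC/C=C\C/C=C\CC1=C(C/C=C\[C@@H](CCC(=O)OC)OC(C)=O)C(=O)C=CO1 | intermediate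
17 | epoxy oxyallyl zwitterion (6-oxabicyclo[3.1.0]hexenyl cation with C9 oxide, epoxide across C11 and C12) | CC/C=C\C/C=C\C[C@@]12O[C@H]2C=C([O-])[C+]1C/C=C\[C@@H](CCC(=O)OC)OC(C)=O | intermediate
18 | epoxy dienol (C7=C8 alkene, C9–C10 enol, epoxide across C11 and C12) | CC/C=C\C/C=C\C[C@@]12O[C@H]2C=C(O)/C1=C/C=C\[C@@H](CCC(=O)OC)OC(C)=O | intermediate
19 | methyl (4R,5Z,7E)-4-acetoxy-7-[(2S)-2-hydroxy-2-[(2Z,5Z)-octa-2,5-dien-1-yl]-5-oxocyclopent-3-en-1-ylidene]hept-5-enoate | CC/C=C\C/C=C\C[C@]1(O)C=CC(=O)/C1=C/C=C\[C@@H](CCC(=O)OC)OC(C)=O | intermediate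
20 | methyl (4R,5Z,7E)-4-acetoxy-7-[(2S)-2-acetoxy-2-[(2Z,5Z)-octa-2,5-dien-1-yl]-5-oxocyclopent-3-en-1-ylidene]hept-5-enoate | CC/C=C\C/C=C\C[C@]1(OC(C)=O)C=CC(=O)/C1=C/C=C\[C@@H](CCC(=O)OC)OC(C)=O | target

**Step count**

Total: 12 steps. Longest linear sequence: 9 steps (steps 4–12, from 7 and 8).

**Steps most likely to fail**

Step 11. Capture of the zwitterion by the medium, or its oxygen walk to the 2-pyranone, may outrun proton loss, and the dienone may isomerise under the lamp. The fallback is the known aldol–dehydration construction of the alkylidenecyclopentenone; it sets out from 12 and comes back at 20.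
- Lindlar semihydrogenation of 12 gives methyl (4R,5Z)-4-acetoxy-7-hydroxyhept-5-enoate F1, and buffered Dess–Martin oxidation gives methyl (4R,5Z)-4-acetoxy-7-oxohept-5-enoate F2.
- For the ring, allenylmagnesium bromide adds to one carbonyl of commercial cyclopent-4-ene-1,3-dione to give racemic 4-hydroxy-4-(prop-2-yn-1-yl)cyclopent-2-en-1-one F3.
- The terminal alkyne of F3 is coupled (CuI, NaI, Cs2CO3, DMF) with (2Z)-1-bromopent-2-ene F4 (from commercial (2Z)-pent-2-en-1-ol and PBr3) to give 4-hydroxy-4-[(5Z)-oct-5-en-2-yn-1-yl]cyclopent-2-en-1-one F5, and Lindlar reduction gives 4-hydroxy-4-[(2Z,5Z)-octa-2,5-dien-1-yl]cyclopent-2-en-1-one F6.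
- The alkoxide enolate of F6 (LiN(i-Pr)2, 2.2 equiv, THF, −78 °C) adds to F2 to give methyl (4R,5Z)-4-acetoxy-7-hydroxy-7-{2-hydroxy-2-[(2Z,5Z)-octa-2,5-dien-1-yl]-5-oxocyclopent-3-en-1-yl}hept-5-enoate F7.
- Exhaustive acetylation (Ac2O, DMAP) gives methyl (4R,5Z)-4,7-diacetoxy-7-{2-acetoxy-2-[(2Z,5Z)-octa-2,5-dien-1-yl]-5-oxocyclopent-3-en-1-yl}hept-5-enoate F8, from which DBU removes acetic acid across C7–C8 to give 20 together with its C12 epimer (the ring partner is racemic), separated by HPLC. Step 12 is then not needed.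

Step 8. O-alkylation, double alkylation or base-induced migration of the C14=C15 alkene into conjugation with the ketone may erode the C-propargylation. The fallback reverses the order of the two C–C bond formations; it sets out from 13 and comes back at 15.
- The lithium enolate of commercial (E)-4-methoxybut-3-en-2-one (LiN(SiMe3)2, THF, −78 °C) is alkylated with 13 to give methyl (4R,10E)-4-acetoxy-11-methoxy-9-oxoundec-10-en-5-ynoate F9.
- The enolate of F9 (LiN(SiMe3)2, 2 equiv, −78 °C) is acylated with 3 to give methyl (4R,11Z,14Z)-4-acetoxy-8-[(2E)-3-methoxyprop-2-enoyl]-9-oxoheptadeca-11,14-dien-5-ynoate F10.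
- CF3CO2H closes F10 directly to 15, so the mono-alkylated β,γ-unsaturated diketone is never held under carbonate.

Step 3. Deprotonation of the acid chloride to a ketene, migration of its β,γ-double bond or O-acylation of the enolate may compete with C-acylation. The fallback replaces acylation by aldol addition and oxidation; it sets out from 1 and comes back at 6.
- Buffered Dess–Martin oxidation of 1 at 0 °C gives (3Z,6Z)-nona-3,6-dienal F11, used at once.
- Addition of enolate 5 at −78 °C gives (7Z,10Z)-5-hydroxy-1,1-dimethoxytrideca-7,10-dien-3-one F12, and a second Dess–Martin oxidation gives 6.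

**Further compounds**

F1 | step 11 | methyl (4R,5Z)-4-acetoxy-7-hydroxyhept-5-enoate | COC(=O)CC[C@@H](OC(C)=O)/C=C\CO
F2 | step 11 | methyl (4R,5Z)-4-acetoxy-7-oxohept-5-enoate | COC(=O)CC[C@@H](OC(C)=O)/C=C\C=O
F3 | step 11 | 4-hydroxy-4-(prop-2-yn-1-yl)cyclopent-2-en-1-one (racemic) | C#CCC1(O)CC(=O)C=C1
F4 | step 11 | (2Z)-1-bromopent-2-ene | CC/C=C\CBr
F5 | step 11 | 4-hydroxy-4-[(5Z)-oct-5-en-2-yn-1-yl]cyclopent-2-en-1-one (racemic) | CC/C=C\CC#CCC1(O)CC(=O)C=C1
F6 | step 11 | 4-hydroxy-4-[(2Z,5Z)-octa-2,5-dien-1-yl]cyclopent-2-en-1-one (racemic) | CC/C=C\C/C=C\CC1(O)CC(=O)C=C1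
F7 | step 11 | methyl (4R,5Z)-4-acetoxy-7-hydroxy-7-{2-hydroxy-2-[(2Z,5Z)-octa-2,5-dien-1-yl]-5-oxocyclopent-3-en-1-yl}hept-5-enoate (diastereomer mixture) | CC/C=C\C/C=C\CC1(O)C=CC(=O)C1C(O)/C=C\[C@@H](CCC(=O)OC)OC(C)=O
F8 | step 11 | methyl (4R,5Z)-4,7-diacetoxy-7-{2-acetoxy-2-[(2Z,5Z)-octa-2,5-dien-1-yl]-5-oxocyclopent-3-en-1-yl}hept-5-enoate (diastereomer mixture) | CC/C=C\C/C=C\CC1(OC(C)=O)C=CC(=O)C1C(OC(C)=O)/C=C\[C@@H](CCC(=O)OC)OC(C)=O
F9 | step 8 | methyl (4R,10E)-4-acetoxy-11-methoxy-9-oxoundec-10-en-5-ynoate | COC(=O)CC[C@@H](OC(C)=O)C#CCCC(=O)/C=C/OC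
F10 | step 8 | methyl (4R,11Z,14Z)-4-acetoxy-8-[(2E)-3-methoxyprop-2-enoyl]-9-oxoheptadeca-11,14-dien-5-ynoate | CC/C=C\C/C=C\CC(=O)C(CC#C[C@@H](CCC(=O)OC)OC(C)=O)C(=O)/C=C/OC
F11 | step 3 | (3Z,6Z)-nona-3,6-dienal | CC/C=C\C/C=C\CC=O
F12 | step 3 | (7Z,10Z)-5-hydroxy-1,1-dimethoxytrideca-7,10-dien-3-one | CC/C=C\C/C=C\CC(O)CC(=O)CC(OC)OC
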